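The ten-membered carbocycle is disconnected at C9–C10. The C9 ketone lies between the oxygenated C8 and the (Z)-C1=C10 alkene, so it is treated as an oxidised allylic alcohol formed when a (Z)-C10 alkenylchromium adds to a C9 aldehyde. This one nickel/chromium-mediated operation makes C9–C10 and completes the ten-membered ring beside the finished cis-fused α-methylene γ-lactone (C6/C7), which holds both reacting chains on one face. The cyclisation substrate is a monocyclic cis lactone with the (Z,Z)-iododienyl chain on C6 and a C8-silyloxy C9-aldehyde on C7. It is assembled by zinc-mediated union of a neryl-derived iododienal with a glyceraldehyde-derived 2-(bromomethyl)acrylate.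

Key step: step 12

Remark: germacrane numbering is used (lactone C12(=O)–O–C6, ring fusion C6/C7, ester oxygen on C8, ketone C9, C14 on C10, C15 on C4) and the SMILES strings are decisive for stereochemistry. C8 is carried as a triethylsilyl ether because the bis-silyl ether of the C8/C9 diol gives the C9 aldehyde in one operation and the group later leaves with buffered fluoride. Neryl acetate is taken as the commercial form of nerol.

Step 1
Reactants: 1 neryl acetate, (2Z)-3,7-dimethylocta-2,6-dien-1-yl acetate
Product: 2 (2Z)-5-(3,3-dimethyloxiran-2-yl)-3-methylpent-2-en-1-yl acetate (racemic at the oxirane carbon)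
Conditions: mCPBA, CH2Cl2, 0 °C
Reagents that add atoms: 3-chloroperbenzoic acid, OOC(=O)c1cccc(Cl)c1
Why: Prilezhaev epoxidation selects the remote, more electron-rich 6,7-alkene because the 2,3-alkene is deactivated by the allylic acetate; the racemic oxirane centre is destroyed in step 2.

Step 2
Reactants: 2 (2Z)-5-(3,3-dimethyloxiran-2-yl)-3-methylpent-2-en-1-yl acetate
Product: 4 (2Z)-3-methyl-6-oxohex-2-en-1-yl acetate, via diol 3 (not isolated)
Conditions: H5IO6, THF/H2O, 0 °C → rt
Reagents that add atoms: water, O (it enters diol 3)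
Why: Aqueous periodic acid first hydrates the epoxide to diol 3 and then cleaves it (Malaprade glycol cleavage) to the aldehyde and acetone, conditions under which the (Z)-allylic acetate is inert.

Step 3
Reactants: 4 (2Z)-3-methyl-6-oxohex-2-en-1-yl acetate
Product: 5 (2Z,6Z)-7-iodo-3-methylocta-2,6-dien-1-yl acetate
Conditions: EtPPh3I, n-BuLi, THF, 0 °C → rt; I2, −78 °C; NaN(SiMe3)2, −20 °C; then 4, −78 → −20 °C
Reagents that add atoms: ethyltriphenylphosphonium iodide, CC[P+](c1ccccc1)(c1ccccc1)c1ccccc1.[I-]; iodine, II
Why: Stork–Zhao-type Wittig olefination with the α-iodoethylidene ylide runs under kinetic control through the cis-oxaphosphetane of a non-stabilised ylide, which places iodine cis to the chain and gives the (Z)-alkenyl iodide, while the acetate should not be attacked at low temperature.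

Step 4
Reactants: 5 (2Z,6Z)-7-iodo-3-methylocta-2,6-dien-1-yl acetate
Product: 6 (2Z,6Z)-7-iodo-3-methylocta-2,6-dien-1-ol
Conditions: K2CO3 (cat.), MeOH, 0 °C → rt
Reagents that add atoms: none
Why: Carbonate-catalysed methanolysis (transesterification) removes the acetate without touching the alkenyl iodide or either alkene geometry.

Step 5
Reactants: 6 (2Z,6Z)-7-iodo-3-methylocta-2,6-dien-1-ol
Product: 7 (2Z,6Z)-7-iodo-3-methylocta-2,6-dienal
Conditions: TEMPO (cat.), PhI(OAc)2, CH2Cl2, rt
Reagents that add atoms: none
Why: The TEMPO/PhI(OAc)2 oxoammonium oxidation converts the allylic alcohol into the enal under non-isomerising conditions, so the (2Z) geometry of this neral-type aldehyde should be kept.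

Step 6
Reactants: 8 (S)-glyceraldehyde acetonide, (4S)-2,2-dimethyl-1,3-dioxolane-4-carbaldehyde; 9 methyl acrylate
Product: 10 methyl 2-{hydroxy[(4S)-2,2-dimethyl-1,3-dioxolan-4-yl]methyl}prop-2-enoate (both carbinol epimers)
Conditions: DABCO, 1,4-dioxane/H2O, rt
Reagents that add atoms: none
Why: The Morita–Baylis–Hillman reaction forms the C7–C11 bond; the new carbinol centre is formed without control but is removed in step 7, and the weak amine base should leave the dioxolane stereocentre (the future C8) intact.

Step 7
Reactants: 10 methyl 2-{hydroxy[(4S)-2,2-dimethyl-1,3-dioxolan-4-yl]methyl}prop-2-enoate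
Product: 11 methyl (2Z)-2-(bromomethyl)-3-[(4R)-2,2-dimethyl-1,3-dioxolan-4-yl]prop-2-enoate
Conditions: NBS, Me2S, CH2Cl2, 0 °C → rt
Reagents that add atoms: N-bromosuccinimide, O=C1CCC(=O)N1Br
Why: Activation of the allylic hydroxyl as an alkoxysulfonium salt (Corey–Kim reagent) and SN2' attack by bromide transpose the allylic system, both carbinol epimers converging on the more stable (Z) isomer with the dioxolane trans to the ester.

Step 8
Reactants: 7 (2Z,6Z)-7-iodo-3-methylocta-2,6-dienal; 11 methyl (2Z)-2-(bromomethyl)-3-[(4R)-2,2-dimethyl-1,3-dioxolan-4-yl]prop-2-enoate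
Product: 14 (4S,5S)-4-[(4R)-2,2-dimethyl-1,3-dioxolan-4-yl]-5-[(1Z,5Z)-6-iodo-2-methylhepta-1,5-dien-1-yl]-3-methylideneoxolan-2-one (cis lactone acetonide), via allylzinc bromide 12 (not isolated), via bromozinc alkoxide 13 (not isolated)
Conditions: activated Zn dust, THF, 0 °C → rt, then 40 °C; sat. aq. NH4Cl work-up
Reagents that add atoms: none
Why: In this zinc-mediated Barbier allylation with lactonisation (Dreiding–Schmidt reaction), allylzinc 12 adds 1,2 to the enal through a six-membered chair transition state with the dioxolane cis to the CH2Zn group, which gives the syn adduct and hence the cis lactone (C6), while C7 is set by attack anti to the C8–O bond in the conformer that keeps H8 in the alkene plane to avoid allylic 1,3-strain (Felkin-type control by the glyceraldehyde-derived centre); zinc alkoxide 13 then closes the five-membered lactone.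

Step 9
Reactants: 14 cis lactone acetonide
Product: 15 (4R,5S)-4-[(1R)-1,2-dihydroxyethyl]-5-[(1Z,5Z)-6-iodo-2-methylhepta-1,5-dien-1-yl]-3-methylideneoxolan-2-one
Conditions: AcOH/H2O (4:1), 35 °C
Reagents that add atoms: none
Why: Acid-catalysed hydrolysis of the terminal isopropylidene acetal in aqueous acetic acid is mild enough to spare the allylic lactone, the α-methylene group and the alkenyl iodide, and the absence of base avoids acyl migration of the lactone to the liberated hydroxyls.

Step 10
Reactants: 15 diol lactone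
Product: 16 (4S,5S)-4-[(1R)-1,2-bis(triethylsilyloxy)ethyl]-5-[(1Z,5Z)-6-iodo-2-methylhepta-1,5-dien-1-yl]-3-methylideneoxolan-2-one
Conditions: TESOTf, 2,6-lutidine, CH2Cl2, −78 °C
Reagents that add atoms: triethylsilyl trifluoromethanesulfonate, CC[Si](CC)(CC)OS(=O)(=O)C(F)(F)F
Why: Silylation of both hydroxyls with the silyl triflate and a hindered pyridine base is fast and non-nucleophilic at low temperature, so the conjugate acceptor is not touched and no stereocentre is affected.

Step 11
Reactants: 16 bis(triethylsilyl) ether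
Product: 18 (2R)-2-[(2S,3S)-2-[(1Z,5Z)-6-iodo-2-methylhepta-1,5-dien-1-yl]-4-methylidene-5-oxooxolan-3-yl]-2-(triethylsilyloxy)acetaldehyde, via primary alcohol 17 (not isolated)
Conditions: (COCl)2, DMSO, CH2Cl2, −78 → −40 °C; Et3N, −78 → 0 °C
Reagents that add atoms: none
Why: Under Swern conditions a primary triethylsilyl ether is cleaved and oxidised in situ through alcohol 17 while the hindered secondary silyl ether survives (selective Swern oxidation of primary silyl ethers), and the low temperature keeps the α-silyloxy aldehyde from epimerising at C8.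

Step 12
Reactants: 18 cis lactone with the (Z,Z)-iododienyl chain on C6 and the C8-silyloxy C9-aldehyde on C7
Product: 20 (6S,7S,8R,9S)-9-hydroxy-8-(triethylsilyloxy)germacra-1(10)Z,4Z,11(13)-trien-12,6-olide (the 9R epimer would be carried on as well), via alkenylchromium dichloride 19 (not isolated)
Conditions: CrCl2 (10 equiv), NiCl2 (cat.), degassed DMSO, rt, slow addition of 18 to about 2 mM
Reagents that add atoms: none
Why: Divalent chromium reduces NiCl2 to zerovalent nickel, which adds oxidatively to the C10–I bond without loss of the (Z) geometry; transmetallation gives the trivalent alkenylchromium 19, which attacks the C9 aldehyde (intramolecular Nozaki–Hiyama–Kishi reaction, the nickel/chromium alkenyl halide–aldehyde coupling that is the closest known type and is routinely used for medium rings bearing lactones and enoates). The ten-membered carbocycle is closed in the 10-exo-trig mode, the carbonyl oxygen remaining outside the ring. The new C9 centre is expected to arise by Felkin–Anh attack anti to the C8 silyloxy group, but its sense is irrelevant because step 13 oxidises C9. The step requires attack on the aldehyde only, retention of the C1=C10 geometry and no epimerisation at C8: the alkenylchromium is too weakly basic to enolise the aldehyde and too weakly nucleophilic to add to the lactone carbonyl or the α-methylene acceptor. Cyclisation is favoured over oligomerisation by slow addition at high dilution and by the cis lactone, which projects the C5 and C8 chains from the same face of the five-membered ring and so shortens the C9···C10 distance.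

Step 13
Reactants: 20 bicyclic C9 allylic alcohol
Product: 21 (6S,7S,8R)-9-oxo-8-(triethylsilyloxy)germacra-1(10)Z,4Z,11(13)-trien-12,6-olide
Conditions: Dess–Martin periodinane, CH2Cl2, 0 °C → rt
Reagents that add atoms: none
Why: Dess–Martin oxidation of the secondary allylic alcohol gives the C9 enone under neutral conditions, removes the C9 stereocentre and should not enolise C8.

Step 14
Reactants: 21 C9 enone silyl ether
Product: 22 (6S,7R,8R)-8-hydroxy-9-oxogermacra-1(10)Z,4Z,11(13)-trien-12,6-olide
Conditions: HF·pyridine, pyridine, THF, 0 °C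
Reagents that add atoms: none
Why: Buffered HF·pyridine cleaves the secondary silyl ether (fluoride-mediated desilylation) without strong base, so the α-hydroxy ketone should be released without epimerisation at C8 or isomerisation of the α-methylene lactone (the C7 descriptor changes only through priorities).

Step 15
Reactants: 23 angelic acid, (2Z)-2-methylbut-2-enoic acid
Product: 24 (2Z)-2-methylbut-2-en-1-ol
Conditions: LiAlH4, Et2O, 0 °C → rt
Reagents that add atoms: none
Why: Hydride reduction of the carboxylic acid with LiAlH4 gives the allylic alcohol by 1,2-reduction, and the (Z) geometry of the trisubstituted alkene should be retained at this temperature.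

Step 16
Reactants: 24 (2Z)-2-methylbut-2-en-1-ol
Product: 25 [(2R,3S)-2,3-dimethyloxiran-2-yl]methanol
Conditions: Ti(OiPr)4 (cat.), D-(−)-diethyl tartrate (cat.), t-BuOOH, 4 Å molecular sieves, CH2Cl2, −20 °C
Reagents that add atoms: tert-butyl hydroperoxide, CC(C)(C)OO
Why: In the Sharpless asymmetric epoxidation the (−)-tartrate complex delivers the peroxide oxygen to the alkene face that gives the (2R,3S)-epoxy alcohol, the syn-stereospecific transfer keeps the two methyl groups trans as in angelic acid, and any minor enantiomer would end as a separable diastereomer of 28.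

Step 17
Reactants: 25 [(2R,3S)-2,3-dimethyloxiran-2-yl]methanol
Product: 26 (2S,3S)-2,3-dimethyloxirane-2-carboxylic acid
Conditions: RuCl3·xH2O (cat.), NaIO4, MeCN/CCl4/H2O, 0 °C → rt
Reagents that add atoms: water, O
Why: Catalytic RuO4 oxidation (RuCl3/NaIO4) takes the primary alcohol through the aldehyde hydrate to the acid without opening the epoxide; the C2 descriptor becomes S only because the substituent priorities change.

Step 18
Reactants: 22 C8 α-hydroxy ketone; 26 (2S,3S)-2,3-dimethyloxirane-2-carboxylic acid
Product: 28 target CNP0183761.1, via mixed anhydride 27 (not isolated)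
Conditions: 26, 2,4,6-trichlorobenzoyl chloride, Et3N, toluene, rt; then 22, DMAP, toluene, rt
Reagents that add atoms: none
Why: In the Yamaguchi esterification the acid is activated as mixed anhydride 27 and transferred by DMAP to the C8 hydroxyl with retention at C8 and at both epoxide carbons, the mild amine base and short exposure limiting α-ketol isomerisation.

Compound list
1 | neryl acetate, (2Z)-3,7-dimethylocta-2,6-dien-1-yl acetate | CC(C)=CCC/C(C)=C\COC(C)=O | starting material
2 | (2Z)-5-(3,3-dimethyloxiran-2-yl)-3-methylpent-2-en-1-yl acetate (racemic oxirane) | CC(=O)OC/C=C(/C)CCC1OC1(C)C | intermediate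
3 | (2Z)-6,7-dihydroxy-3,7-dimethyloct-2-en-1-yl acetate (diol, not isolated) | CC(=O)OC/C=C(/C)CCC(O)C(C)(C)O | intermediate
4 | (2Z)-3-methyl-6-oxohex-2-en-1-yl acetate | CC(=O)OC/C=C(/C)CCC=O | intermediate
5 | (2Z,6Z)-7-iodo-3-methylocta-2,6-dien-1-yl acetate | CC(=O)OC/C=C(/C)CC/C=C(/C)I | intermediate
6 | (2Z,6Z)-7-iodo-3-methylocta-2,6-dien-1-ol | OC/C=C(/C)CC/C=C(/C)I | intermediate
7 | (2Z,6Z)-7-iodo-3-methylocta-2,6-dienal | O=C/C=C(/C)CC/C=C(/C)I | intermediate
8 | (S)-glyceraldehyde acetonide | CC1(C)OC[C@@H](C=O)O1 | starting material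
9 | methyl acrylate | C=CC(=O)OC | starting material
10 | methyl 2-{hydroxy[(4S)-2,2-dimethyl-1,3-dioxolan-4-yl]methyl}prop-2-enoate (carbinol epimers) | COC(=O)C(=C)C(O)[C@@H]1COC(C)(C)O1 | intermediate
11 | methyl (2Z)-2-(bromomethyl)-3-[(4R)-2,2-dimethyl-1,3-dioxolan-4-yl]prop-2-enoate | COC(=O)/C(CBr)=C/[C@@H]1COC(C)(C)O1 | intermediate
12 | allylzinc bromide from 11 (not isolated) | COC(=O)/C(C[Zn]Br)=C/[C@@H]1COC(C)(C)O1 | intermediate
13 | bromozinc alkoxide of the syn hydroxy ester (not isolated) | COC(=O)C(=C)[C@@H]([C@@H](O[Zn]Br)/C=C(/C)CC/C=C(/C)I)[C@@H]1COC(C)(C)O1 | intermediate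
14 | (4S,5S)-4-[(4R)-2,2-dimethyl-1,3-dioxolan-4-yl]-5-[(1Z,5Z)-6-iodo-2-methylhepta-1,5-dien-1-yl]-3-methylideneoxolan-2-one | C=C1C(=O)O[C@@H](/C=C(/C)CC/C=C(/C)I)[C@H]1[C@@H]2COC(C)(C)O2 | intermediate
15 | (4R,5S)-4-[(1R)-1,2-dihydroxyethyl]-5-[(1Z,5Z)-6-iodo-2-methylhepta-1,5-dien-1-yl]-3-methylideneoxolan-2-one | C=C1C(=O)O[C@@H](/C=C(/C)CC/C=C(/C)I)[C@H]1[C@@H](O)CO | intermediate
16 | (4S,5S)-4-[(1R)-1,2-bis(triethylsilyloxy)ethyl]-5-[(1Z,5Z)-6-iodo-2-methylhepta-1,5-dien-1-yl]-3-methylideneoxolan-2-one | C=C1C(=O)O[C@@H](/C=C(/C)CC/C=C(/C)I)[C@H]1[C@@H](O[Si](CC)(CC)CC)CO[Si](CC)(CC)CC | intermediate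
17 | (4S,5S)-4-[(1R)-2-hydroxy-1-(triethylsilyloxy)ethyl]-5-[(1Z,5Z)-6-iodo-2-methylhepta-1,5-dien-1-yl]-3-methylideneoxolan-2-one (not isolated) | C=C1C(=O)O[C@@H](/C=C(/C)CC/C=C(/C)I)[C@H]1[C@@H](O[Si](CC)(CC)CC)CO | intermediate
18 | (2R)-2-[(2S,3S)-2-[(1Z,5Z)-6-iodo-2-methylhepta-1,5-dien-1-yl]-4-methylidene-5-oxooxolan-3-yl]-2-(triethylsilyloxy)acetaldehyde | C=C1C(=O)O[C@@H](/C=C(/C)CC/C=C(/C)I)[C@H]1[C@@H](O[Si](CC)(CC)CC)C=O | intermediate
19 | alkenylchromium dichloride derived from 18 (not isolated) | C=C1C(=O)O[C@@H](/C=C(/C)CC/C=C(/C)[Cr](Cl)Cl)[C@H]1[C@@H](O[Si](CC)(CC)CC)C=O | intermediate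
20 | (6S,7S,8R,9S)-9-hydroxy-8-(triethylsilyloxy)germacra-1(10)Z,4Z,11(13)-trien-12,6-olide | C=C1C(=O)O[C@H]2/C=C(/C)CC/C=C(/C)[C@H](O)[C@H](O[Si](CC)(CC)CC)[C@@H]12 | intermediate
21 | (6S,7S,8R)-9-oxo-8-(triethylsilyloxy)germacra-1(10)Z,4Z,11(13)-trien-12,6-olide | C=C1C(=O)O[C@H]2/C=C(/C)CC/C=C(/C)C(=O)[C@H](O[Si](CC)(CC)CC)[C@@H]12 | intermediate
22 | (6S,7R,8R)-8-hydroxy-9-oxogermacra-1(10)Z,4Z,11(13)-trien-12,6-olide | C=C1C(=O)O[C@H]2/C=C(/C)CC/C=C(/C)C(=O)[C@H](O)[C@@H]12 | intermediate
23 | angelic acid, (2Z)-2-methylbut-2-enoic acid | C/C=C(/C)C(=O)O | starting material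
24 | (2Z)-2-methylbut-2-en-1-ol | C/C=C(/C)CO | intermediate
25 | [(2R,3S)-2,3-dimethyloxiran-2-yl]methanol | OC[C@@]1(C)O[C@H]1C | intermediate
26 | (2S,3S)-2,3-dimethyloxirane-2-carboxylic acid | OC(=O)[C@@]1(C)O[C@H]1C | intermediate
27 | (2S,3S)-2,3-dimethyloxirane-2-carboxylic 2,4,6-trichlorobenzoic anhydride (not isolated) | O=C(OC(=O)[C@@]1(C)O[C@H]1C)c1c(Cl)cc(Cl)cc1Cl | intermediate
28 | (6S,7S,8R)-9-oxogermacra-1(10)Z,4Z,11(13)-trien-12,6-olid-8-yl (2S,3S)-2,3-dimethyloxirane-2-carboxylate, CNP0183761.1 | C=C1C(=O)O[C@H]2/C=C(/C)CC/C=C(/C)C(=O)[C@H](OC(=O)[C@@]3(C)O[C@H]3C)[C@@H]12 | target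

Total step count: 18 steps.
Longest linear sequence: 13 steps (steps 1–5, 8–14 and 18, from neryl acetate).

Steps most likely to fail

Step 12. Intermolecular coupling (oligomerisation) or protonation of the alkenylchromium may outrun the strained ten-membered closure. The fallback forms the same C9–C10 bond by an intramolecular Stille acylation; it sets out from 18 and returns at 21, so step 13 is skipped. Aldehyde 18 would be stannylated with Me3SnSnMe3 and Pd(PPh3)4 (cat.) in toluene with retention of geometry to give the (Z)-alkenyl(trimethyl)stannane aldehyde F1. Pinnick oxidation (NaClO2, NaH2PO4, 2-methylbut-2-ene, t-BuOH/H2O) would give the stannane carboxylic acid F2. 1-Chloro-N,N,2-trimethylprop-1-en-1-amine in CH2Cl2 would convert it under neutral conditions into the stannane acid chloride F3. Pd2(dba)3 with tri(2-furyl)phosphine under CO (1 atm, to suppress decarbonylation) in THF at high dilution would then couple the acyl and alkenyl ends and give enone 21 directly.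

Step 8. The syn selectivity may erode through E/Z equilibration of the allylzinc or reversible addition during lactonisation, and the facial bias exerted by C8 may be insufficient. The fallback replaces the fluxional allylzinc by a configurationally fixed allylboronate; it sets out from 10 (and 7) and returns at 14. Adduct 10 would be acetylated (Ac2O, pyridine, DMAP cat.) to the allylic acetate F4. Borylation with B2pin2, CuCl, LiCl and KOAc in DMF proceeds with allylic transposition and would give the 2-(methoxycarbonyl)allylboronate F5 with the dioxolane cis to the CH2B group. Thermal allylboration of enal 7 in toluene passes through a closed boron chair transition state, which is stereospecific for the syn adduct and subject to the same allylic-strain-controlled attack anti to the C8–O bond; oxidative-free aqueous work-up would give the syn hydroxy ester F6, in which stereoisomers can be separated. PPTS (cat.) in toluene at 50 °C would then close the lactone to 14.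

Step 18. Acylation of the hindered C8 hydroxyl may be slow, and the amine base may meanwhile cause α-ketol isomerisation or transfer of the lactone acyl group to O8. The fallback installs the epoxy ester before ring closure, so that no free α-hydroxy ketone is ever formed; it sets out from 15 (and 26) and returns at 28. Diol 15 would be silylated selectively at the primary hydroxyl (TESCl, imidazole, CH2Cl2, −40 °C) to the primary triethylsilyl ether F7. Yamaguchi esterification of its C8 hydroxyl with 26 would give the C8 epoxy ester F8. Swern conditions would convert the primary silyl ether directly into the C8 epoxy ester C9 aldehyde F9. The nickel/chromium ring closure of step 12 (CrCl2, NiCl2 cat., DMSO, high dilution) would give the bicyclic C9 alcohol F10, and Dess–Martin oxidation would give 28.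

Further compounds
F1 | step 12 | (Z)-alkenyl(trimethyl)stannane aldehyde (18 with SnMe3 in place of iodine) | C=C1C(=O)O[C@@H](/C=C(/C)CC/C=C(/C)[Sn](C)(C)C)[C@H]1[C@@H](O[Si](CC)(CC)CC)C=O
F2 | step 12 | stannane carboxylic acid | C=C1C(=O)O[C@@H](/C=C(/C)CC/C=C(/C)[Sn](C)(C)C)[C@H]1[C@@H](O[Si](CC)(CC)CC)C(=O)O
F3 | step 12 | stannane acid chloride | C=C1C(=O)O[C@@H](/C=C(/C)CC/C=C(/C)[Sn](C)(C)C)[C@H]1[C@@H](O[Si](CC)(CC)CC)C(=O)Cl
F4 | step 8 | methyl 2-{acetoxy[(4S)-2,2-dimethyl-1,3-dioxolan-4-yl]methyl}prop-2-enoate | COC(=O)C(=C)C(OC(C)=O)[C@@H]1COC(C)(C)O1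
F5 | step 8 | methyl (2E)-3-[(4R)-2,2-dimethyl-1,3-dioxolan-4-yl]-2-[(4,4,5,5-tetramethyl-1,3,2-dioxaborolan-2-yl)methyl]prop-2-enoate | COC(=O)/C(CB2OC(C)(C)C(C)(C)O2)=C/[C@@H]1COC(C)(C)O1
F6 | step 8 | syn hydroxy ester (free alcohol corresponding to 13) | COC(=O)C(=C)[C@@H]([C@@H](O)/C=C(/C)CC/C=C(/C)I)[C@@H]1COC(C)(C)O1
F7 | step 18 | primary triethylsilyl ether of diol 15 | C=C1C(=O)O[C@@H](/C=C(/C)CC/C=C(/C)I)[C@H]1[C@@H](O)CO[Si](CC)(CC)CC
F8 | step 18 | C8 (2S,3S)-2,3-dimethyloxirane-2-carboxylate of F7 | C=C1C(=O)O[C@@H](/C=C(/C)CC/C=C(/C)I)[C@H]1[C@@H](OC(=O)[C@@]2(C)O[C@H]2C)CO[Si](CC)(CC)CC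
F9 | step 18 | C8 epoxy ester C9 aldehyde | C=C1C(=O)O[C@@H](/C=C(/C)CC/C=C(/C)I)[C@H]1[C@@H](OC(=O)[C@@]2(C)O[C@H]2C)C=O
F10 | step 18 | bicyclic C9 alcohol carrying the C8 epoxy ester (either C9 epimer) | C=C1C(=O)O[C@H]2/C=C(/C)CC/C=C(/C)[C@H](O)[C@H](OC(=O)[C@@]3(C)O[C@H]3C)[C@@H]12
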